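**Plan**

1. Retrosynthetic cuts: (a) the six O-protecting groups (five benzyl ethers and one acetate on ring B); (b) the C8–C8'' biaryl bond, by Negishi coupling of (S)-8-iodoflavanone 20 with 8-zincated tri-O-benzylapigenin 24; (c) in ring C of the flavanone half the O1–C8a and C4–C4a bonds together, which removes ring A as an aryne and leaves a β-lactone.
2. Enabling feature: ring C (O1, C2, C3, C4, C4a, C8a) is a β-lactone ring (O1–C2–C3–C4=O) with the ortho carbon pair C8a/C4a of ring A inserted into its O1–C4 acyl–oxygen bond. The C5 oxygen next to C4a steers a 3,5-dioxygenated benzyne into exactly this orientation.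
3. Forward order: aryne precursor 8 from phenol 1 (3 steps); four-membered lactone 16 from acid chloride 9 (4 steps); two-atom ring expansion of 16 by aryne 17, which gives rings A and C of the flavanone at once; C8 iodination; coupling with the flavone half made from apigenin; hydrogenolysis and deacetylation.
4. Stereochemistry: C2 (S) is set by asymmetric transfer hydrogenation of β-keto ester 12 and carried with retention through lactonisation and ring expansion, neither of which touches the C2–O1 bond. The para-acetoxy group on ring B is a helper that keeps the benzylic lactone from ionising; it is removed in the last step.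

Key step: step 8

Remark: the target string defines only C2 (S); the fourfold ortho-substituted C8–C8'' axis is left uncontrolled, and whatever rotamer mixture about it forms is accepted.

**Route**

Step 1
Reactants: 1 3,5-bis(benzyloxy)phenol
Product: 2 3,5-bis(benzyloxy)phenyl N-isopropylcarbamate
Conditions: i-PrNCO, Et3N (cat.), CH2Cl2, rt
Reagents that add atoms: isopropyl isocyanate, CC(C)N=C=O
Why: Base-catalysed addition of the phenol to the isocyanate (carbamoylation) installs an N-monoalkyl carbamate, which is a strong ortho-directing group that can later be removed under mild conditions.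

Step 2
Reactants: 2 3,5-bis(benzyloxy)phenyl N-isopropylcarbamate
Product: 6 3,5-bis(benzyloxy)-2-(trimethylsilyl)phenyl N-isopropylcarbamate, via N-silyl carbamate 3 (not isolated), via ortho-lithiated carbamate 4 (not isolated), via doubly silylated carbamate 5 (not isolated)
Conditions: TBSOTf, TMEDA, Et2O, 0 °C to rt; n-BuLi, TMEDA, −78 °C; TMSCl, −78 °C to rt; aq. NaHSO4
Reagents that add atoms: chlorotrimethylsilane, C[Si](C)(C)Cl
Why: Directed ortho-metalation of the carbamate, N-protected in situ by silylation, should lithiate the position between the carbamate and a benzyloxy group (the two such positions are equivalent by symmetry); TMSCl traps the aryllithium and the N-silyl group is lost on acidic work-up.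

Step 3
Reactants: 6 3,5-bis(benzyloxy)-2-(trimethylsilyl)phenyl N-isopropylcarbamate
Product: 8 3,5-bis(benzyloxy)-2-(trimethylsilyl)phenyl trifluoromethanesulfonate, via silylphenol 7 (not isolated)
Conditions: DBU, Et2NH, MeCN, 40 °C; then PhNTf2, rt
Reagents that add atoms: N-phenylbis(trifluoromethanesulfonimide), O=S(=O)(N(c1ccccc1)S(=O)(=O)C(F)(F)F)C(F)(F)F
Why: DBU-promoted E1cB loss of isopropyl isocyanate (trapped by Et2NH as a urea) frees the phenol, which is triflated in the same flask to give the o-silylaryl triflate aryne precursor.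

Step 4
Reactants: 9 4-acetoxybenzoyl chloride; 10 Meldrum's acid
Product: 12 benzyl 3-(4-acetoxyphenyl)-3-oxopropanoate, via acyl Meldrum's acid 11 (not isolated)
Conditions: pyridine, CH2Cl2, 0 °C to rt; then BnOH, toluene, 100 °C
Reagents that add atoms: benzyl alcohol, OCc1ccccc1
Why: C-acylation of Meldrum's acid followed by thermal alcoholysis through the acylketene is the standard two-carbon homologation of an acid chloride to a β-keto ester, and the neutral conditions should leave the aryl acetate intact.

Step 5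
Reactants: 12 benzyl 3-(4-acetoxyphenyl)-3-oxopropanoate
Product: 13 benzyl (S)-3-(4-acetoxyphenyl)-3-hydroxypropanoate
Conditions: RuCl(p-cymene)[(S,S)-TsDPEN] (1 mol %), HCO2H/Et3N (5:2), CH2Cl2, 30 °C
Reagents that add atoms: none
Why: Noyori–Ikariya asymmetric transfer hydrogenation of an aryl ketone, in which the (S,S)-configured ruthenium hydride (CH–π contact between the substrate aryl ring and the η6-arene) should deliver hydride to the face that gives the (S)-benzylic alcohol, as for acetophenone-type substrates.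

Step 6
Reactants: 13 benzyl (S)-3-(4-acetoxyphenyl)-3-hydroxypropanoate
Product: 14 (S)-3-(4-acetoxyphenyl)-3-hydroxypropanoic acid
Conditions: H2 (1 atm), Pd/C (10 %), EtOAc, rt
Reagents that add atoms: none
Why: Neutral hydrogenolysis of the benzyl ester frees the acid without hydrolytic conditions that would cleave the aryl acetate, and the secondary benzylic alcohol, deactivated by the para-acetoxy group, should not be cleaved.

Step 7
Reactants: 14 (S)-3-(4-acetoxyphenyl)-3-hydroxypropanoic acid
Product: 16 (S)-4-(4-acetoxyphenyl)oxetan-2-one, via mixed sulfonic anhydride 15 (not isolated)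
Conditions: PhSO2Cl, pyridine, 0 to 4 °C
Reagents that add atoms: none
Why: Carboxyl-activation lactonisation, in which the β-hydroxyl closes the four-membered ring by 4-exo-trig acyl substitution on the mixed anhydride, so the C–O stereocentre is untouched (retention), while the electron-poor acetoxyaryl group should suppress benzylic ionisation and decarboxylation of the lactone.

Step 8
Reactants: 16 (S)-4-(4-acetoxyphenyl)oxetan-2-one; 8 3,5-bis(benzyloxy)-2-(trimethylsilyl)phenyl trifluoromethanesulfonate
Product: 19 4-[(2S)-5,7-bis(benzyloxy)-4-oxochroman-2-yl]phenyl acetate, via aryne 17 (not isolated), via oxonium aryl anion 18 (not isolated)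
Conditions: CsF, MeCN/toluene (1:1), rt, 8 (1.5 equiv) added slowly
Reagents that add atoms: none
Why: Proposed new method: fluoride-induced 1,2-elimination of 8 gives aryne 17, the ring oxygen of the strained lactone adds to the aryne carbon remote from the flanking benzyloxy group to give ortho-oxonio aryl anion 18, and the carbanion, held beside the acyl carbon, adds to the lactone carbonyl while the acyl–oxygen bond breaks (a 1,2 acyl shift from O to C), so that the two aryne carbons end up inside the former O–C(=O) bond. The closest known reaction types are aryne σ-insertion into the N–C(=O) bond of β-lactams (ring expansion to 2,3-dihydroquinolin-4-ones), into the O–C(=O) bond of carboxylic acids and into the C–O bond of epoxides, and the two-carbon ring expansion of cyclic β-keto esters by aryne acyl-alkylation; insertion into a lactone O–acyl bond is the untested extension. Ring C closes by exo-trig attack of the aryl anion on the ring carbonyl through a fused four-membered alkoxide that fragments with release of the β-lactone strain; should fluoride open the lactone first to the alkoxide acyl fluoride, O-arylation followed by 6-exo-trig acylation would lead to the same product. No stereocentre is formed: C2 keeps the (S) configuration of 16 because the C2–O1 bond is never broken, and the para-acetoxy group disfavours benzylic ionisation. The step needs regioselectivity (oxygen at C8a, acyl at C4a), which the benzyloxy group next to the aryne should secure by placing the developing negative charge on the carbon beside it, as in other additions to 3-alkoxyarynes, and chemoselectivity for the lactone oxygen over fluoride and solvent, which slow addition of 8 is meant to favour.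

Step 9
Reactants: 19 4-[(2S)-5,7-bis(benzyloxy)-4-oxochroman-2-yl]phenyl acetate
Product: 20 4-[(2S)-5,7-bis(benzyloxy)-8-iodo-4-oxochroman-2-yl]phenyl acetate
Conditions: NIS, TFA (cat.), MeCN, 0 °C to rt
Reagents that add atoms: N-iodosuccinimide, O=C1CCC(=O)N1I
Why: Electrophilic aromatic iodination of the most electron-rich ring, where in 5-O-alkylated 5,7-dioxygenated flavonoids C8 (para to the C5 oxygen, flanked by only one benzyloxy group) should be preferred over C6 (between two benzyloxy groups), while the acetoxy-bearing ring B is deactivated.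

Step 10
Reactants: 21 apigenin
Product: 22 5,7-bis(benzyloxy)-2-[4-(benzyloxy)phenyl]-4H-chromen-4-one
Conditions: BnBr (excess), K2CO3, KI (cat.), DMF, 80 °C
Reagents that add atoms: benzyl bromide, BrCc1ccccc1
Why: Williamson etherification of all three phenols, with excess reagent and heat to alkylate the hydrogen-bonded 5-hydroxyl as well.

Step 11
Reactants: 22 5,7-bis(benzyloxy)-2-[4-(benzyloxy)phenyl]-4H-chromen-4-one
Product: 23 5,7-bis(benzyloxy)-2-[4-(benzyloxy)phenyl]-8-iodo-4H-chromen-4-one
Conditions: NIS, TFA (cat.), CH2Cl2/MeCN, rt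
Reagents that add atoms: N-iodosuccinimide, O=C1CCC(=O)N1I
Why: Electrophilic aromatic iodination, which on 5,7-dialkoxyflavones should go to C8, the position para to the C5 oxygen and the less hindered of the two free positions of the phloroglucinol ring.

Step 12
Reactants: 23 5,7-bis(benzyloxy)-2-[4-(benzyloxy)phenyl]-8-iodo-4H-chromen-4-one; 20 4-[(2S)-5,7-bis(benzyloxy)-8-iodo-4-oxochroman-2-yl]phenyl acetate
Product: 25 4-[(2S)-5,7-bis(benzyloxy)-8-{5,7-bis(benzyloxy)-2-[4-(benzyloxy)phenyl]-4-oxo-4H-chromen-8-yl}-4-oxochroman-2-yl]phenyl acetate, via arylzinc iodide 24 (not isolated)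
Conditions: Zn dust, LiCl, THF, 50 °C; then 20, Pd2(dba)3 (2.5 mol %), RuPhos (10 mol %), THF/NMP, 70 °C
Reagents that add atoms: none
Why: Negishi coupling, in which LiCl-assisted zinc insertion into the C–I bond tolerates the pyranone carbonyl, the bulky dialkylbiarylphosphine is established for biaryls with four ortho substituents, and the non-basic arylzinc should leave the base-labile C2 centre and the aryl acetate untouched.

Step 13
Reactants: 25 4-[(2S)-5,7-bis(benzyloxy)-8-{5,7-bis(benzyloxy)-2-[4-(benzyloxy)phenyl]-4-oxo-4H-chromen-8-yl}-4-oxochroman-2-yl]phenyl acetate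
Product: 26 4-[(2S)-8-[5,7-dihydroxy-2-(4-hydroxyphenyl)-4-oxo-4H-chromen-8-yl]-5,7-dihydroxy-4-oxochroman-2-yl]phenyl acetate
Conditions: H2 (1 atm), Pd/C (10 %), EtOAc/MeOH, rt
Reagents that add atoms: none
Why: Catalytic hydrogenolysis of the five aryl benzyl ethers under neutral conditions, which should be faster than reduction of the flavone C2''=C3'' bond or cleavage of the C2–O1 bond and cannot epimerise C2.

Step 14
Reactants: 26 4-[(2S)-8-[5,7-dihydroxy-2-(4-hydroxyphenyl)-4-oxo-4H-chromen-8-yl]-5,7-dihydroxy-4-oxochroman-2-yl]phenyl acetate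
Product: 27 (2S)-8-[5,7-dihydroxy-2-(4-hydroxyphenyl)-4-oxo-4H-chromen-8-yl]-5,7-dihydroxy-2-(4-hydroxyphenyl)chroman-4-one
Conditions: HCl (1.25 M in MeOH), rt
Reagents that add atoms: none
Why: Acid-catalysed methanolysis (transesterification) of the phenolic acetate, chosen because acid, unlike base, should not open the flavanone ring through a chalcone or quinone methide, so C2 stays (S).

**Compound list**

1 | 3,5-bis(benzyloxy)phenol | Oc1cc(OCc2ccccc2)cc(OCc2ccccc2)c1 | starting material
2 | 3,5-bis(benzyloxy)phenyl N-isopropylcarbamate | CC(C)NC(=O)Oc1cc(OCc2ccccc2)cc(OCc2ccccc2)c1 | intermediate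
3 | 3,5-bis(benzyloxy)phenyl N-(tert-butyldimethylsilyl)-N-isopropylcarbamate | CC(C)N([Si](C)(C)C(C)(C)C)C(=O)Oc1cc(OCc2ccccc2)cc(OCc2ccccc2)c1 | intermediate
4 | 3,5-bis(benzyloxy)-2-lithiophenyl N-(tert-butyldimethylsilyl)-N-isopropylcarbamate | CC(C)N([Si](C)(C)C(C)(C)C)C(=O)Oc1cc(OCc2ccccc2)cc(OCc2ccccc2)c1[Li] | intermediate
5 | 3,5-bis(benzyloxy)-2-(trimethylsilyl)phenyl N-(tert-butyldimethylsilyl)-N-isopropylcarbamate | CC(C)N([Si](C)(C)C(C)(C)C)C(=O)Oc1cc(OCc2ccccc2)cc(OCc2ccccc2)c1[Si](C)(C)C | intermediate
6 | 3,5-bis(benzyloxy)-2-(trimethylsilyl)phenyl N-isopropylcarbamate | CC(C)NC(=O)Oc1cc(OCc2ccccc2)cc(OCc2ccccc2)c1[Si](C)(C)C | intermediate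
7 | 3,5-bis(benzyloxy)-2-(trimethylsilyl)phenol | Oc1cc(OCc2ccccc2)cc(OCc2ccccc2)c1[Si](C)(C)C | intermediate
8 | 3,5-bis(benzyloxy)-2-(trimethylsilyl)phenyl trifluoromethanesulfonate | C[Si](C)(C)c1c(OCc2ccccc2)cc(OCc2ccccc2)cc1OS(=O)(=O)C(F)(F)F | intermediate
9 | 4-acetoxybenzoyl chloride | CC(=O)Oc1ccc(C(=O)Cl)cc1 | starting material
10 | Meldrum's acid (2,2-dimethyl-1,3-dioxane-4,6-dione) | CC1(C)OC(=O)CC(=O)O1 | starting material
11 | 5-[(4-acetoxyphenyl)(hydroxy)methylidene]-2,2-dimethyl-1,3-dioxane-4,6-dione | CC(=O)Oc1ccc(C(O)=C2C(=O)OC(C)(C)OC2=O)cc1 | intermediate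
12 | benzyl 3-(4-acetoxyphenyl)-3-oxopropanoate | CC(=O)Oc1ccc(C(=O)CC(=O)OCc2ccccc2)cc1 | intermediate
13 | benzyl (S)-3-(4-acetoxyphenyl)-3-hydroxypropanoate | CC(=O)Oc1ccc([C@@H](O)CC(=O)OCc2ccccc2)cc1 | intermediate
14 | (S)-3-(4-acetoxyphenyl)-3-hydroxypropanoic acid | CC(=O)Oc1ccc([C@@H](O)CC(=O)O)cc1 | intermediate
15 | (S)-3-(4-acetoxyphenyl)-3-hydroxypropanoic benzenesulfonic anhydride | CC(=O)Oc1ccc([C@@H](O)CC(=O)OS(=O)(=O)c2ccccc2)cc1 | intermediate
16 | (S)-4-(4-acetoxyphenyl)oxetan-2-one | CC(=O)Oc1ccc([C@@H]2CC(=O)O2)cc1 | intermediate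
17 | 3,5-bis(benzyloxy)benzyne | C1#CC(OCc2ccccc2)=CC(OCc2ccccc2)=C1 | intermediate
18 | (S)-configured O-aryl oxetanonium aryl anion (lactone oxygen bonded to the aryne carbon, carbanion on the neighbouring carbon) | CC(=O)Oc1ccc([C@@H]2CC(=O)[O+]2c2[c-]c(OCc3ccccc3)cc(OCc3ccccc3)c2)cc1 | intermediate
19 | 4-[(2S)-5,7-bis(benzyloxy)-4-oxochroman-2-yl]phenyl acetate | CC(=O)Oc1ccc([C@@H]2CC(=O)c3c(OCc4ccccc4)cc(OCc4ccccc4)cc3O2)cc1 | intermediate
20 | 4-[(2S)-5,7-bis(benzyloxy)-8-iodo-4-oxochroman-2-yl]phenyl acetate | CC(=O)Oc1ccc([C@@H]2CC(=O)c3c(OCc4ccccc4)cc(OCc4ccccc4)c(I)c3O2)cc1 | intermediate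
21 | apigenin (5,7-dihydroxy-2-(4-hydroxyphenyl)-4H-chromen-4-one) | O=c1cc(-c2ccc(O)cc2)oc2cc(O)cc(O)c12 | starting material
22 | 5,7-bis(benzyloxy)-2-[4-(benzyloxy)phenyl]-4H-chromen-4-one | O=c1cc(-c2ccc(OCc3ccccc3)cc2)oc2cc(OCc3ccccc3)cc(OCc3ccccc3)c12 | intermediate
23 | 5,7-bis(benzyloxy)-2-[4-(benzyloxy)phenyl]-8-iodo-4H-chromen-4-one | O=c1cc(-c2ccc(OCc3ccccc3)cc2)oc2c(I)c(OCc3ccccc3)cc(OCc3ccccc3)c12 | intermediate
24 | {5,7-bis(benzyloxy)-2-[4-(benzyloxy)phenyl]-4-oxo-4H-chromen-8-yl}zinc iodide | O=c1cc(-c2ccc(OCc3ccccc3)cc2)oc2c([Zn]I)c(OCc3ccccc3)cc(OCc3ccccc3)c12 | intermediate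
25 | 4-[(2S)-5,7-bis(benzyloxy)-8-{5,7-bis(benzyloxy)-2-[4-(benzyloxy)phenyl]-4-oxo-4H-chromen-8-yl}-4-oxochroman-2-yl]phenyl acetate | CC(=O)Oc1ccc([C@@H]2CC(=O)c3c(OCc4ccccc4)cc(OCc4ccccc4)c(-c4c(OCc5ccccc5)cc(OCc5ccccc5)c5c(=O)cc(-c6ccc(OCc7ccccc7)cc6)oc45)c3O2)cc1 | intermediate
26 | 4-[(2S)-8-[5,7-dihydroxy-2-(4-hydroxyphenyl)-4-oxo-4H-chromen-8-yl]-5,7-dihydroxy-4-oxochroman-2-yl]phenyl acetate | CC(=O)Oc1ccc([C@@H]2CC(=O)c3c(O)cc(O)c(-c4c(O)cc(O)c5c(=O)cc(-c6ccc(O)cc6)oc45)c3O2)cc1 | intermediate
27 | (2S)-8-[5,7-dihydroxy-2-(4-hydroxyphenyl)-4-oxo-4H-chromen-8-yl]-5,7-dihydroxy-2-(4-hydroxyphenyl)chroman-4-one (CNP0339995.1) | O=C1C[C@@H](c2ccc(O)cc2)Oc2c1c(O)cc(O)c2-c1c(O)cc(O)c2c(=O)cc(-c3ccc(O)cc3)oc12 | target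

**Totals and risks**

Total step count: 14. Longest linear sequence: 9 steps (steps 4, 5, 6, 7, 8, 9, 12, 13, 14).

Steps most likely to fail:

1. Step 8 (ring expansion by the aryne). The weakly nucleophilic lactone oxygen may not intercept the aryne before fluoride or solvent consume it. Attack through the carbonyl oxygen, or benzylic ionisation with decarboxylation, would cost yield and configurational purity. The fallback uses known chemistry, sets out from carbamate 2 and comes back at 19. The in situ N-silylation and ortho-lithiation of step 2 (3, then 4) are repeated and the aryllithium is quenched with N-methoxy-N-methylacetamide to give 2-acetyl-3,5-bis(benzyloxy)phenyl N-isopropylcarbamate F1. DBU/Et2NH then frees 1-[2,4-bis(benzyloxy)-6-hydroxyphenyl]ethan-1-one F2. DMF dimethyl acetal converts this into (E)-1-[2,4-bis(benzyloxy)-6-hydroxyphenyl]-3-(dimethylamino)prop-2-en-1-one F3, which should cyclise with HCl to 5,7-bis(benzyloxy)-4H-chromen-4-one F4. Asymmetric conjugate addition of 4-acetoxyphenylboronic acid to F4 (Pd(OCOCF3)2, (R)-t-BuPyOx, NH4PF6, H2O, ClCH2CH2Cl, 60 °C) should then give 19; the ligand hand is chosen by analogy with cyclic enones to give the (2S) product.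

2. Step 12 (Negishi coupling). Zinc insertion into the electron-rich, doubly ortho-substituted C–I bond may be sluggish, and protodezincation may outrun the slow transmetalation and reductive elimination at a fourfold ortho-substituted axis. The fallback sets out from iodide 23 and comes back at 25. Palladium-catalysed borylation of 23 with pinacolborane (PdCl2(MeCN)2, SPhos, Et3N, dioxane, 80 °C) should give 5,7-bis(benzyloxy)-2-[4-(benzyloxy)phenyl]-8-(4,4,5,5-tetramethyl-1,3,2-dioxaborolan-2-yl)-4H-chromen-4-one F5. Suzuki–Miyaura coupling of F5 with 20 (Pd2(dba)3, SPhos, anhydrous K3PO4, toluene, 80 °C) should lead to 25; the anhydrous, weakly basic medium is chosen to limit ring opening at C2 and loss of the acetate.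

3. Step 13 (hydrogenolysis). Reduction of the flavone C2''=C3'' double bond or hydrogenolytic opening of the benzylic C2–O1 bond may set in before all five benzyl ethers are gone. The fallback sets out from 25 and comes back at 26, with no new compound on the way. The benzyl ethers are removed without hydrogen by BCl3 in CH2Cl2 at −78 °C with pentamethylbenzene as scavenger for the benzyl cation, which should leave the acetate, the pyranone double bond and C2 untouched.

Further compounds
F1 | step 8 | 2-acetyl-3,5-bis(benzyloxy)phenyl N-isopropylcarbamate | CC(C)NC(=O)Oc1cc(OCc2ccccc2)cc(OCc2ccccc2)c1C(C)=O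
F2 | step 8 | 1-[2,4-bis(benzyloxy)-6-hydroxyphenyl]ethan-1-one | CC(=O)c1c(O)cc(OCc2ccccc2)cc1OCc1ccccc1
F3 | step 8 | (E)-1-[2,4-bis(benzyloxy)-6-hydroxyphenyl]-3-(dimethylamino)prop-2-en-1-one | CN(C)/C=C/C(=O)c1c(O)cc(OCc2ccccc2)cc1OCc1ccccc1
F4 | step 8 | 5,7-bis(benzyloxy)-4H-chromen-4-one | O=c1ccoc2cc(OCc3ccccc3)cc(OCc3ccccc3)c12
F5 | step 12 | 5,7-bis(benzyloxy)-2-[4-(benzyloxy)phenyl]-8-(4,4,5,5-tetramethyl-1,3,2-dioxaborolan-2-yl)-4H-chromen-4-one | O=c1cc(-c2ccc(OCc3ccccc3)cc2)oc2c(B3OC(C)(C)C(C)(C)O3)c(OCc3ccccc3)cc(OCc3ccccc3)c12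
F0 | step 13 | none | none
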